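**Remarks on the chemistry (assumptions)**

- 3-Ethoxycyclobut-2-en-1-one, chloroacetaldehyde dimethyl acetal, prenyl bromide and vanillin are taken as catalogue chemicals.
- Ring A is pentasubstituted, not fully substituted: C6 keeps its hydrogen.
- The O1 phenol is carried as a methoxymethyl (MOM) ether from before the acylation until ring C is closed. An unprotected 2'-hydroxychalcone is deprotonated under nucleophilic epoxidation conditions, and under base its epoxide closes at the α-carbon (five-membered ring) instead of at the benzylic carbon.
- Methoxyacetylene (volatile, hazardous) is never isolated; its sodium salt is alkylated in the flask in which it is formed.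

## Structural features

The target is a (2R,3R)-dihydroflavonol. A benzene ring A is fused to a dihydropyranone ring C (a chroman-4-one), a 4-hydroxy-3-methoxyphenyl ring B sits on C2, and a hydroxyl sits on C3. The stereocentres C2 and C3 are adjacent and trans; C3 lies α to the C4 ketone and C2 is a benzylic ether carbon para to a phenol. Ring A carries O1 on C8a, a 3-methylbut-2-enyl (prenyl) group on C8, OMe on C7, hydrogen on C6, a chelated OH on C5 and the acyl carbon C4 on C4a. Fragile elements are the trisubstituted prenyl alkene (acid, electrophiles, oxidants, hydrogenation), the α-ketol (epimerisation, dehydrogenation to the flavonol, base-induced opening at O1–C2) and the free phenols. The real difficulty is the regiochemistry of ring A: three different oxygen functions must be told apart, and the prenyl group must sit between O1 and the 7-OMe and not on C6. The second task is the absolute configuration of the trans-2,3 pair. The key step exploits the 1,3,5-oxygen pattern of ring A: C8a(O)–C8(prenyl)–C7(OMe) maps onto a ynol ether and C6–C5(O)–C4a onto a vinylketene, so ring A is assembled with O1 as its only free hydroxyl, next to the unsubstituted C4a.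

## Logic of the disconnections

**20 to 19.** The O5–CH2 bond of an ethyl ether is restored. O5 leaves the ring-forming step as an ethyl ether and is the one oxygen that must stay inert and distinct from O1 until ring C exists. The gain is that 19 has only one hydroxyl-bearing position on ring A that could ever have cyclised. The forward cleavage must tell O5–Et from two aryl methyl ethers and spare the prenyl alkene and the α-ketol; the peri relationship of O5 to C4=O makes this possible.

**19 to 17 (through 18).** The O1–C2 bond is cut and both phenols are returned to their MOM ethers. C2 is benzylic and para to an oxygen of ring B, so it is the natural electrophilic carbon of an oxirane, and the C3–O bond is already present. The two adjacent stereocentres collapse into one trans-oxirane and ring C is opened. The forward step needs acid, not base, so that O1 attacks the benzylic carbon in a 6-endo sense; the α-carbon must keep its configuration and the closure must end 2,3-trans.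

**17 to 16.** Both C–O bonds of the oxirane are cut. An E-enone is the simplest achiral precursor of a trans-α,β-epoxy ketone, and all stereochemistry disappears from the intermediate. The forward step needs a nucleophilic, face-selective oxidant that ignores the electron-rich prenyl alkene, with O1 masked.

**16 to 13 and 15.** The enone C=C bond (future C2–C3) is cut. An aldol condensation divides the molecule into two halves of similar size, which makes the route convergent. The forward step needs the enolate of a hindered methyl ketone, E-geometry, and no premature oxa-Michael closure.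

**15 to 14.** The O–CH2 bond of the ring-B MOM ether is cut. The phenol of ring B must be masked against base and peroxide, and the mask falls off in the same acid step that closes ring C. The forward step is a simple O-alkylation.

**13 to 11 (through 12).** The aryl–acyl bond C4a–C4 is cut. C4a is the ring position between O1 and O5, and the MOM group on O1 can direct a base there. The arene loses its acyl group and one operation adds the two-carbon unit. Metalation must choose C4a over C6 and over the benzylic/allylic CH2 of the prenyl group.

**11 to 10.** The O–CH2 bond of the MOM ether on O1 is cut. Since 10 has exactly one free hydroxyl, protection is unambiguous and makes no special demand.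

**10 to 4 and 5 (through 6, 7, 8, 9).** The bonds C8a–C8, C6–C7 and C4a–C8a are cut. Every ring-A substituent is then already attached to one of two small acyclic or four-membered pieces, and the phenol oxygen is the former ketone oxygen. The ring is dismantled completely and no regiochemical choice remains on an arene. The forward step needs one orientation of a [2+2] event and tolerance of the prenyl alkene at about 110 °C.

**4 to 1 and 2 (through 3).** The C(sp)–CH2 bond is cut, and the triple bond is traced back to an acetal by two eliminations. Both fragments are commodity chemicals. The forward step must alkylate the acetylide at the primary allylic carbon without isolating the free alkyne.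

## Other disconnections considered

**Alternative 1:** The cut is C2–C3 of ring C. The forward step treats diazoketone A1 with enantiopure Rh2(PTTL)4, dirhodium tetrakis[N-phthaloyl-tert-leucinate], as whichever antipode gives the (2S) product. A1 is a 2-diazoacetyl arene whose O1 carries the ring-B benzyl group, on a ring A that already bears the prenyl group, the 7-OMe and a 5-silyloxy group. Loss of N2 gives a rhodium carbene at C3, which would insert into one of the two enantiotopic benzylic C–H bonds of O1–CH2–aryl to give flavanone A2.
- In its favour: the bond formation is catalytic and sets C2 directly. The C–H bond is activated by O1 and by an electron-rich aryl group. Ring B enters by a plain O-benzylation.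
- Better than the chosen plan: the O5 silyl ether would come off with fluoride, which is milder than the Lewis-acid de-ethylation of step 9.
- Against it: the carbene has other outlets. It can attack the O1 lone pair (oxonium ylide, then benzyl shift to a benzofuranone), add to ring B, or add to the prenyl alkene. A six-membered C–H insertion is less favoured than the usual five-membered mode.
- Against it: A2 lacks the C3 hydroxyl. It would have to be added by enolate oxidation, and a flavanone enolate can open by β-elimination of O1, which would erase C2.
- Comparison: A1 presupposes the same regiodefined ring A, so this cut does not address the main structural problem, which the chosen plan solves in one step with three bonds. Mechanistically it is an enantiodetermining metal-carbene insertion against a pericyclic cascade on achiral material. Catalyst control of absolute configuration is equal in kind to the poly-L-leucine epoxidation of the chosen plan. Step economy is expected to be worse because of the diazo transfer and the late hydroxylation.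

**Alternative 2:** The cut is C4a–C5, so ring A is formed last. The forward step treats dihydropyranone A3 with Mg(OMe)2. A3 has both stereocentres in place and carries on C8a a chain made of the prenyl-bearing carbon C8 and a β-methoxy enoate. Deprotonation at C8 gives a magnesium dienolate conjugated through C8a=C4a to C4=O. C4a attacks the ester carbon, methanol is lost, and enolisation aromatises ring A to give A4.
- In its favour: the logic is polyketide-like and every ring-A substituent is fixed by chain connectivity.
- Equal to the chosen plan: regiocontrol on ring A is complete in both.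
- Better than the chosen plan: O5 emerges directly as the free chelated phenol, so no dealkylation is needed.
- Against it: A3 needs a long linear synthesis (an enantioenriched 2-aryl-3-silyloxy-dihydropyranone, then a prenylated, masked ketoester chain of defined enoate geometry).
- Against it: the basic step exposes C3, which is α to the ketone, to epimerisation, and exposes the O1–C2 bond to β-elimination.
- Comparison: this cut forms one C–C bond under ionic, basic conditions with the stereocentres present. The chosen plan forms three bonds under neutral thermal conditions before any stereocentre exists. Step economy favours the chosen plan.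

**Alternative 3:** The cut is C3=C4. The forward step treats diene A5 with second-generation Grubbs catalyst, RuCl2(H2IMes)(PCy3)(=CHPh). A5 has a vinyl group on C4a and an O1–CH(aryl)–CH=CH2 ether, and ring-closing metathesis with loss of ethylene would give flav-3-ene A6.
- In its favour: six-membered ring closure by metathesis is neutral and usually dependable, and C2 could be set beforehand by an asymmetric allylic etherification.
- Better than the chosen plan: O5 is a MOM ether that would leave with the other acetal in one mild acid step.
- Against it: the prenyl alkene is a second metathesis partner. Closure of the allyl ether vinyl onto it would give a seven-membered benzoxepine with loss of 2-methylpropene, and cross-metathesis could truncate it.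
- Against it: A6 lacks both the C3 hydroxyl and the C4 ketone. Two oxidations of C3=C4 would be needed in the presence of the more electron-rich prenyl alkene, which electrophilic oxidants prefer, with facial control from C2 alone.
- Against it: A5 requires enantioselective O-alkylation of a phenol flanked by two ortho substituents.
- Comparison: it is equal to the chosen plan in needing a regiodefined ring A but does not provide one. Mechanistically it trades substrate-inherent regiocontrol for a chemoselectivity problem at ruthenium and again at the oxidation stage. Step economy is worse because the oxidation level of C3 and C4 must be adjusted after ring closure.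

Key step: step 2

## Route

**Step 1**
Reactants: 1 2-chloro-1,1-dimethoxyethane (chloroacetaldehyde dimethyl acetal); 2 1-bromo-3-methylbut-2-ene (prenyl bromide)
Product: 4 1-methoxy-5-methylhex-4-en-1-yne, via sodium methoxyacetylide 3 (not isolated)
Conditions: NaNH2 (3.1 equiv), liq. NH3, −33 °C; then 2, −33 °C → rt
Reagents that add atoms: none
Why: Double elimination (HCl, then MeOH) and deprotonation by NaNH2 should turn 1 directly into acetylide 3, which is alkylated by SN2 at the primary allylic carbon of 2 (one-flask synthesis of 1-alkoxyalk-1-ynes in liquid ammonia). The free alkyne is never handled, and the methyl ynol ether has no β-hydrogen on oxygen, so it cannot fragment by retro-ene reaction on later heating.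

**Step 2**
Reactants: 5 3-ethoxycyclobut-2-en-1-one; 4 1-methoxy-5-methylhex-4-en-1-yne
Product: 10 5-ethoxy-3-methoxy-2-(3-methylbut-2-enyl)phenol, via vinylketene 6 (not isolated), via vinylcyclobutenone 7 (not isolated), via dienylketene 8 (not isolated), via cyclohexadienone 9 (not isolated)
Conditions: 4 (1.5 equiv), PhMe, 80 → 110 °C, sealed tube
Reagents that add atoms: none
Why: Heating opens 5 by 4π-electrocyclic ring opening to vinylketene 6, whose ketene C=C adds to the electron-rich triple bond of 4 in a [2+2] cycloaddition to give 7, forming C8a–C8 and C6–C7. Under the same conditions 7 reopens to dienylketene 8, which closes ring A by thermal disrotatory 6π-electrocyclisation (forming C4a–C8a) to dienone 9, and 9 tautomerises to phenol 10. The closest known reaction type is the Danheiser benzannulation of cyclobutenones with alkoxyalkynes, which gives resorcinol monoethers. Ring A is the only ring closed and it is closed by the electrocyclisation; no stereocentre is created, the single sp3 centre of 7 being erased on ring opening. The step needs one orientation of the [2+2] event, and the polarisation of the ynol ether secures it: its nucleophilic, prenyl-bearing carbon bonds to the electrophilic ketene carbonyl carbon, so the ketene oxygen becomes the phenol next to the prenyl-bearing carbon. It also needs chemoselectivity for the alkyne over the prenyl alkene, which the much higher nucleophilicity of the ynol ether provides; the alkene cannot reach the ketene of 8 intramolecularly without forming a strained small ring. An excess of 4 should keep 6 from acylating the product phenol.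

**Step 3**
Reactants: 10 5-ethoxy-3-methoxy-2-(3-methylbut-2-enyl)phenol
Product: 11 5-ethoxy-1-methoxy-3-(methoxymethoxy)-2-(3-methylbut-2-enyl)benzene
Conditions: NaH, MOMCl, THF–DMF, 0 °C → rt
Reagents that add atoms: chloromethyl methyl ether (MOMCl), COCCl
Why: O-Alkylation of the single phenoxide (Williamson-type MOM protection) is unambiguous. The acetal masks O1 through the base and peroxide steps, directs the metalation of step 4 and is the acid-labile trigger of step 8.

**Step 4**
Reactants: 11 5-ethoxy-1-methoxy-3-(methoxymethoxy)-2-(3-methylbut-2-enyl)benzene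
Product: 13 1-[6-ethoxy-4-methoxy-2-(methoxymethoxy)-3-(3-methylbut-2-enyl)phenyl]ethanone, via aryllithium 12 (not isolated)
Conditions: n-BuLi, THF, 0 °C; then MeC(O)N(OMe)Me, −78 → 0 °C; H2O
Reagents that add atoms: N-methoxy-N-methylacetamide, CC(=O)N(C)OC
Why: Directed ortho-metalation should remove the ring hydrogen flanked by the chelating OMOM group and OEt (future C4a) in preference to the one between the weaker directors OMe and OEt, and acylation of 12 by the Weinreb amide stops at the ketone. Running without a diamine additive and at low temperature is meant to disfavour deprotonation of the benzylic/allylic CH2.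

**Step 5**
Reactants: 14 vanillin (4-hydroxy-3-methoxybenzaldehyde)
Product: 15 3-methoxy-4-(methoxymethoxy)benzaldehyde
Conditions: MOMCl, K2CO3, acetone, rt
Reagents that add atoms: chloromethyl methyl ether (MOMCl), COCCl
Why: O-Alkylation of the acidic para-formyl phenoxide (MOM protection) keeps ring B neutral during the aldol and epoxidation steps, and the group leaves in the acid step that closes ring C.

**Step 6**
Reactants: 13 1-[6-ethoxy-4-methoxy-2-(methoxymethoxy)-3-(3-methylbut-2-enyl)phenyl]ethanone; 15 3-methoxy-4-(methoxymethoxy)benzaldehyde
Product: 16 (2E)-1-[6-ethoxy-4-methoxy-2-(methoxymethoxy)-3-(3-methylbut-2-enyl)phenyl]-3-[3-methoxy-4-(methoxymethoxy)phenyl]prop-2-en-1-one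
Conditions: KOH, EtOH–H2O, rt
Reagents that add atoms: none
Why: Claisen–Schmidt aldol condensation of a methyl ketone with a non-enolisable aldehyde; dehydration by E1cB should give the E-enone. The MOM ether on O1 prevents oxa-Michael closure to a flavanone.

**Step 7**
Reactants: 16 (2E)-1-[6-ethoxy-4-methoxy-2-(methoxymethoxy)-3-(3-methylbut-2-enyl)phenyl]-3-[3-methoxy-4-(methoxymethoxy)phenyl]prop-2-en-1-one
Product: 17 [(2R,3S)-3-[3-methoxy-4-(methoxymethoxy)phenyl]oxiran-2-yl][6-ethoxy-4-methoxy-2-(methoxymethoxy)-3-(3-methylbut-2-enyl)phenyl]methanone
Conditions: poly-L-leucine (immobilised on silica), urea–H2O2, DBU, THF, rt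
Reagents that add atoms: urea–hydrogen peroxide, NC(N)=O.OO
Why: Juliá–Colonna epoxidation: hydroperoxide adds in conjugate fashion to the enone bound to the helical L-peptide, which selects the face that leads to the (αR,βS) trans-epoxy ketone, and ring closure of the peroxy enolate preserves the trans relationship. The nucleophilic oxidant should leave the isolated prenyl alkene untouched.

**Step 8**
Reactants: 17 [(2R,3S)-3-[3-methoxy-4-(methoxymethoxy)phenyl]oxiran-2-yl][6-ethoxy-4-methoxy-2-(methoxymethoxy)-3-(3-methylbut-2-enyl)phenyl]methanone
Product: 19 (2R,3R)-5-ethoxy-3-hydroxy-2-(4-hydroxy-3-methoxyphenyl)-7-methoxy-8-(3-methylbut-2-enyl)-2,3-dihydrochromen-4-one, via diphenol epoxide 18 (not isolated)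
Conditions: HCl (3 M aq.), MeOH–THF, 50 °C
Reagents that add atoms: none
Why: Acid cleaves both MOM acetals, and the freed O1 opens the protonated oxirane at the benzylic carbon, which the para oxygen of ring B activates (6-endo closure; acid-mediated cyclisation of 2'-(methoxymethoxy)chalcone epoxides to dihydroflavonols). C3 keeps the configuration of the epoxide α-carbon; C2 is set trans either by inversion at the benzylic carbon or, if a benzylic cation intervenes, by the preference for the diequatorial 2,3-trans ring, so both paths should lead to (2R,3R). Once O1 is in the ring, no free hydroxyl remains beside the prenyl group.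

**Step 9**
Reactants: 19 (2R,3R)-5-ethoxy-3-hydroxy-2-(4-hydroxy-3-methoxyphenyl)-7-methoxy-8-(3-methylbut-2-enyl)-2,3-dihydrochromen-4-one
Product: 20 (2R,3R)-3,5-dihydroxy-2-(4-hydroxy-3-methoxyphenyl)-7-methoxy-8-(3-methylbut-2-enyl)-2,3-dihydrochromen-4-one
Conditions: BCl3, CH2Cl2, −78 → 0 °C; then H2O
Reagents that add atoms: none
Why: Chelation-controlled ether cleavage: boron binds between C4=O and the peri oxygen O5, and chloride removes the ethyl group as chloroethane. The methyl ethers on C7 and C3' lack this chelate and should survive at low temperature, and neither stereocentre is involved.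

## Compound list

1 | 2-chloro-1,1-dimethoxyethane (chloroacetaldehyde dimethyl acetal) | COC(CCl)OC | starting material
2 | 1-bromo-3-methylbut-2-ene (prenyl bromide) | CC(C)=CCBr | starting material
3 | sodium methoxyethynide (sodium methoxyacetylide) | COC#[C-].[Na+] | intermediate (not isolated)
4 | 1-methoxy-5-methylhex-4-en-1-yne | COC#CCC=C(C)C | intermediate
5 | 3-ethoxycyclobut-2-en-1-one | CCOC1=CC(=O)C1 | starting material
6 | 3-ethoxybuta-1,3-dien-1-one (vinylketene) | CCOC(=C)C=C=O | intermediate (not isolated)
7 | 4-(1-ethoxyethenyl)-3-methoxy-2-(3-methylbut-2-enyl)cyclobut-2-en-1-one (racemic) | CCOC(=C)C1C(=O)C(CC=C(C)C)=C1OC | intermediate (not isolated)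
8 | (3E)-5-ethoxy-3-methoxy-2-(3-methylbut-2-enyl)hexa-1,3,5-trien-1-one (dienylketene) | O=C=C(CC=C(C)C)/C(OC)=C\C(=C)OCC | intermediate (not isolated)
9 | 5-ethoxy-3-methoxy-2-(3-methylbut-2-enyl)cyclohexa-2,4-dien-1-one | CCOC1=CC(OC)=C(CC=C(C)C)C(=O)C1 | intermediate (not isolated)
10 | 5-ethoxy-3-methoxy-2-(3-methylbut-2-enyl)phenol | CCOc1cc(O)c(CC=C(C)C)c(OC)c1 | intermediate
11 | 5-ethoxy-1-methoxy-3-(methoxymethoxy)-2-(3-methylbut-2-enyl)benzene | CCOc1cc(OCOC)c(CC=C(C)C)c(OC)c1 | intermediate
12 | [6-ethoxy-4-methoxy-2-(methoxymethoxy)-3-(3-methylbut-2-enyl)phenyl]lithium | [Li]c1c(OCC)cc(OC)c(CC=C(C)C)c1OCOC | intermediate (not isolated)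
13 | 1-[6-ethoxy-4-methoxy-2-(methoxymethoxy)-3-(3-methylbut-2-enyl)phenyl]ethanone | CC(=O)c1c(OCC)cc(OC)c(CC=C(C)C)c1OCOC | intermediate
14 | vanillin (4-hydroxy-3-methoxybenzaldehyde) | COc1cc(C=O)ccc1O | starting material
15 | 3-methoxy-4-(methoxymethoxy)benzaldehyde | COCOc1ccc(C=O)cc1OC | intermediate
16 | (2E)-1-[6-ethoxy-4-methoxy-2-(methoxymethoxy)-3-(3-methylbut-2-enyl)phenyl]-3-[3-methoxy-4-(methoxymethoxy)phenyl]prop-2-en-1-one | CCOc1cc(OC)c(CC=C(C)C)c(OCOC)c1C(=O)/C=C/c1ccc(OCOC)c(OC)c1 | intermediate
17 | [(2R,3S)-3-[3-methoxy-4-(methoxymethoxy)phenyl]oxiran-2-yl][6-ethoxy-4-methoxy-2-(methoxymethoxy)-3-(3-methylbut-2-enyl)phenyl]methanone | CCOc1cc(OC)c(CC=C(C)C)c(OCOC)c1C(=O)[C@@H]2O[C@H]2c3ccc(OCOC)c(OC)c3 | intermediate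
18 | [(2R,3S)-3-(4-hydroxy-3-methoxyphenyl)oxiran-2-yl][6-ethoxy-2-hydroxy-4-methoxy-3-(3-methylbut-2-enyl)phenyl]methanone | CCOc1cc(OC)c(CC=C(C)C)c(O)c1C(=O)[C@@H]2O[C@H]2c3ccc(O)c(OC)c3 | intermediate (not isolated)
19 | (2R,3R)-5-ethoxy-3-hydroxy-2-(4-hydroxy-3-methoxyphenyl)-7-methoxy-8-(3-methylbut-2-enyl)-2,3-dihydrochromen-4-one | COc1cc([C@H]2Oc3c(CC=C(C)C)c(OC)cc(OCC)c3C(=O)[C@@H]2O)ccc1O | intermediate
20 | (2R,3R)-3,5-dihydroxy-2-(4-hydroxy-3-methoxyphenyl)-7-methoxy-8-(3-methylbut-2-enyl)-2,3-dihydrochromen-4-one | COc1cc([C@H]2Oc3c(CC=C(C)C)c(OC)cc(O)c3C(=O)[C@@H]2O)ccc1O | target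

## Step count and least certain steps

Total step count: 9. Longest linear sequence: 8 steps (steps 1, 2, 3, 4, 6, 7, 8, 9); step 5 is the side branch.

**Step 2 (key step).** The ring opening of the donor-stabilised cyclobutenone may be slow compared with thermal decay or oligomerisation of the ynol ether. The vinylketene may dimerise, and the product phenol may be acylated by the ketene.
Fallback: it sets out from 4 and returns to the route at 10. Vinylketene 6 would be generated without any cyclobutenone ring opening, by 1,4-dehydrochlorination of (2E)-3-ethoxybut-2-enoyl chloride F1 with Et3N in CH2Cl2 at 0 °C in the presence of 4. F1 would be prepared beforehand from commercial ethyl (2E)-3-ethoxybut-2-enoate by saponification and treatment with oxalyl chloride. The [2+2] adduct 7 would be isolated and then heated in PhMe (80–110 °C) to pass through 8 and 9 to 10.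

**Step 4.** Metalation may occur at the other doubly flanked ring position (between OMe and OEt) or at the benzylic/allylic CH2 of the prenyl group. The hindered aryllithium may also abstract a proton from the amide instead of adding to it.
Fallback: it sets out from 10 and returns at 13.
- MgCl2, Et3N and paraformaldehyde in MeCN at reflux would give 6-ethoxy-2-hydroxy-4-methoxy-3-(3-methylbut-2-enyl)benzaldehyde F2, because the magnesium phenoxide delivers formaldehyde only to the one free ortho position.
- NaH and MOMCl would give 6-ethoxy-4-methoxy-2-(methoxymethoxy)-3-(3-methylbut-2-enyl)benzaldehyde F3.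
- MeMgBr in THF at 0 °C would give 1-[6-ethoxy-4-methoxy-2-(methoxymethoxy)-3-(3-methylbut-2-enyl)phenyl]ethanol F4.
- Dess–Martin periodinane in CH2Cl2 would oxidise F4 to 13.

**Step 7.** Conversion may be slow and facial selectivity insufficient, because the 2',6'-dioxygenated aryl ketone is twisted out of conjugation and the enone is made electron-rich by ring B.
Fallback: it sets out from 11 (through 12) and from 15 and returns at 17. Aryllithium 12 would be quenched with 2-chloro-N-methoxy-N-methylacetamide to give 2-chloro-1-[6-ethoxy-4-methoxy-2-(methoxymethoxy)-3-(3-methylbut-2-enyl)phenyl]ethanone F5. An asymmetric Darzens condensation of F5 with 15 under a cinchona-derived quaternary ammonium phase-transfer catalyst (LiOH, Bu2O) would form the trans-epoxy ketone 17 by C–C bond formation and ring closure. The pseudoenantiomeric catalyst series would be chosen for the (2R,3S) sense.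

**Step 8.** Methanol or chloride may capture the benzylic carbon before O1 is unmasked. The transiently free O1–H may add across the prenyl alkene under acid (chroman formation). Part of the material may close to the 2,3-cis isomer.
Fallback: it sets out from 17 and returns at 19.
- BnSH with catalytic SnCl4 in CH2Cl2 at −20 °C would open the oxirane at the benzylic carbon to (2S)-3-(benzylsulfanyl)-1-[6-ethoxy-4-methoxy-2-(methoxymethoxy)-3-(3-methylbut-2-enyl)phenyl]-2-hydroxy-3-[3-methoxy-4-(methoxymethoxy)phenyl]propan-1-one F6.
- Brief HCl in MeOH at rt would remove the acetals to give (2S)-3-(benzylsulfanyl)-1-[6-ethoxy-2-hydroxy-4-methoxy-3-(3-methylbut-2-enyl)phenyl]-2-hydroxy-3-(4-hydroxy-3-methoxyphenyl)propan-1-one F7.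
- AgBF4 in CH2Cl2 at 0 °C would activate sulfur as a leaving group so that O1 closes ring C to 19, under conditions that are not protic.

**Step 9.** The Lewis acid may lose selectivity: HCl may add to the prenyl alkene, the guaiacol methyl ether may be cleaved through the neighbouring aryloxyboron species, and O1–C2 may ionise with epimerisation at C2.
Fallback: it sets out from 19 and returns at 20.
- TBSOTf and 2,6-lutidine would give (2R,3R)-3-(tert-butyldimethylsilyloxy)-2-[4-(tert-butyldimethylsilyloxy)-3-methoxyphenyl]-5-ethoxy-7-methoxy-8-(3-methylbut-2-enyl)-2,3-dihydrochromen-4-one F8, leaving the C4=O/O5 pair as the only chelating site.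
- MgI2·OEt2 in PhMe–Et2O at 60 °C would remove the ethyl group by iodide attack within the magnesium chelate to give (2R,3R)-3-(tert-butyldimethylsilyloxy)-2-[4-(tert-butyldimethylsilyloxy)-3-methoxyphenyl]-5-hydroxy-7-methoxy-8-(3-methylbut-2-enyl)-2,3-dihydrochromen-4-one F9.
- HF·pyridine in THF would remove both silyl groups to give 20.

## Further compounds

F1 | step 2 | (2E)-3-ethoxybut-2-enoyl chloride | CCO/C(C)=C/C(Cl)=O
F2 | step 4 | 6-ethoxy-2-hydroxy-4-methoxy-3-(3-methylbut-2-enyl)benzaldehyde | CCOc1cc(OC)c(CC=C(C)C)c(O)c1C=O
F3 | step 4 | 6-ethoxy-4-methoxy-2-(methoxymethoxy)-3-(3-methylbut-2-enyl)benzaldehyde | CCOc1cc(OC)c(CC=C(C)C)c(OCOC)c1C=O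
F4 | step 4 | 1-[6-ethoxy-4-methoxy-2-(methoxymethoxy)-3-(3-methylbut-2-enyl)phenyl]ethanol (racemic) | CCOc1cc(OC)c(CC=C(C)C)c(OCOC)c1C(C)O
F5 | step 7 | 2-chloro-1-[6-ethoxy-4-methoxy-2-(methoxymethoxy)-3-(3-methylbut-2-enyl)phenyl]ethanone | ClCC(=O)c1c(OCC)cc(OC)c(CC=C(C)C)c1OCOC
F6 | step 8 | (2S)-3-(benzylsulfanyl)-1-[6-ethoxy-4-methoxy-2-(methoxymethoxy)-3-(3-methylbut-2-enyl)phenyl]-2-hydroxy-3-[3-methoxy-4-(methoxymethoxy)phenyl]propan-1-one (both epimers at C3) | CCOc1cc(OC)c(CC=C(C)C)c(OCOC)c1C(=O)[C@H](O)C(SCc2ccccc2)c3ccc(OCOC)c(OC)c3
F7 | step 8 | (2S)-3-(benzylsulfanyl)-1-[6-ethoxy-2-hydroxy-4-methoxy-3-(3-methylbut-2-enyl)phenyl]-2-hydroxy-3-(4-hydroxy-3-methoxyphenyl)propan-1-one (both epimers at C3) | CCOc1cc(OC)c(CC=C(C)C)c(O)c1C(=O)[C@H](O)C(SCc2ccccc2)c3ccc(O)c(OC)c3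
F8 | step 9 | (2R,3R)-3-(tert-butyldimethylsilyloxy)-2-[4-(tert-butyldimethylsilyloxy)-3-methoxyphenyl]-5-ethoxy-7-methoxy-8-(3-methylbut-2-enyl)-2,3-dihydrochromen-4-one | COc1cc([C@H]2Oc3c(CC=C(C)C)c(OC)cc(OCC)c3C(=O)[C@@H]2O[Si](C)(C)C(C)(C)C)ccc1O[Si](C)(C)C(C)(C)C
F9 | step 9 | (2R,3R)-3-(tert-butyldimethylsilyloxy)-2-[4-(tert-butyldimethylsilyloxy)-3-methoxyphenyl]-5-hydroxy-7-methoxy-8-(3-methylbut-2-enyl)-2,3-dihydrochromen-4-one | COc1cc([C@H]2Oc3c(CC=C(C)C)c(OC)cc(O)c3C(=O)[C@@H]2O[Si](C)(C)C(C)(C)C)ccc1O[Si](C)(C)C(C)(C)C
A1 | alternative 1 | 2-diazo-1-[4-methoxy-2-{[3-methoxy-4-(methoxymethoxy)phenyl]methoxy}-3-(3-methylbut-2-enyl)-6-(triisopropylsilyloxy)phenyl]ethanone | [N-]=[N+]=CC(=O)c1c(O[Si](C(C)C)(C(C)C)C(C)C)cc(OC)c(CC=C(C)C)c1OCc1ccc(OCOC)c(OC)c1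
A2 | alternative 1 | (2S)-7-methoxy-2-[3-methoxy-4-(methoxymethoxy)phenyl]-8-(3-methylbut-2-enyl)-5-(triisopropylsilyloxy)-2,3-dihydrochromen-4-one | COc1cc([C@H]2Oc3c(CC=C(C)C)c(OC)cc(O[Si](C(C)C)(C(C)C)C(C)C)c3C(=O)C2)ccc1OCOC
A3 | alternative 2 | methyl (2E)-4-[(2R,3R)-3-(tert-butyldimethylsilyloxy)-2-[3-methoxy-4-(methoxymethoxy)phenyl]-4-oxo-3,4-dihydro-2H-pyran-6-yl]-3-methoxy-7-methylocta-2,6-dienoate (either configuration at C4 of the chain) | COc1cc([C@H]2OC(C(CC=C(C)C)/C(OC)=C\C(=O)OC)=CC(=O)[C@@H]2O[Si](C)(C)C(C)(C)C)ccc1OCOC
A4 | alternative 2 | (2R,3R)-3-(tert-butyldimethylsilyloxy)-5-hydroxy-7-methoxy-2-[3-methoxy-4-(methoxymethoxy)phenyl]-8-(3-methylbut-2-enyl)-2,3-dihydrochromen-4-one | COc1cc([C@H]2Oc3c(CC=C(C)C)c(OC)cc(O)c3C(=O)[C@@H]2O[Si](C)(C)C(C)(C)C)ccc1OCOC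
A5 | alternative 3 | 2-ethenyl-5-methoxy-1-(methoxymethoxy)-3-{[(1S)-1-[3-methoxy-4-(methoxymethoxy)phenyl]prop-2-enyl]oxy}-4-(3-methylbut-2-enyl)benzene | COc1cc([C@H](C=C)Oc2c(CC=C(C)C)c(OC)cc(OCOC)c2C=C)ccc1OCOC
A6 | alternative 3 | (2S)-7-methoxy-2-[3-methoxy-4-(methoxymethoxy)phenyl]-5-(methoxymethoxy)-8-(3-methylbut-2-enyl)-2H-chromene | COc1cc([C@H]2Oc3c(CC=C(C)C)c(OC)cc(OCOC)c3C=C2)ccc1OCOC
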